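1.50 mM of coupling partner is what the ochre flask keeps when its 1.0 mM of substrate, the limiting reagent, has gone through, if you assume one partner per substrate.

| flask | substrate | coupling partner | remark | time |
|---|---|---|---|---|
| ochre | 1 mM | 2.5 mM | the very flask that is asked about, followed so far |  |
| green | 1 mM | 1.7 mM | run made earlier |  |
| flask | 1.0 mM | 2.50 mM |  | 3.0 h |

- ochre (time / min: target / %, over-reaction product / %): 6.00: 3.7, 7.5; 10.0: 4.6, 15.2; 15.0: 3.3, 22.5; 25.0: 3.4, 37.5; 40.0: 2.3, 53.1; 80.0: 1.2, 78.2
- green (time / min: target / %, over-reaction product / %): 5.00: 4.2, 5.5; 15.0: 3.1, 18.4; 25.0: 2.6, 30.1; 40.0: 2.3, 44.0; 60.0: 1.9, 56.3; 80.0: 2.0, 65.5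

(scatter of a reading: 0.5 percentage points)

- the numbers in the tables scatter by 0.5 percentage points (one standard deviation)

1. share of target in target plus over-reaction product at 50 s
2. share of target in target plus over-reaction product at 12 min
3. share of target in target plus over-reaction product at 3.0 h
4. which of target and over-reaction product there is more of at 3.0 h

Call P whatever is neither target nor product. In the ochre run P falls from 44.6% to 20.6% between 40.0 min and 80.0 min, a rate of 0.0193 min⁻¹, with about 1.83 mM of partner at hand. In the green run it falls from 53.7% to 32.5% over the same span, a rate of 0.0126 min⁻¹, with about 1.13 mM at hand. Dividing gives 0.01058 mM⁻¹ min⁻¹ and 0.01110 mM⁻¹ min⁻¹, so the two readings nearly agree. Their mean is κ, the rate of loss of P per mM of partner at hand, 0.01084 mM⁻¹ min⁻¹; at any moment the loss looks pseudo-first-order.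

Now take two extreme flasks. With partner held at 2.50 mM, P at 3.0 h is 0.762%; with partner held at 1.50 mM, it is 5.36%. The ochre flask lies between them, because its partner starts at 2.50 mM and sinks towards the lower 1.50 mM. Put P back into the partner: with D the partner kept at the end and P counted in mM, partner is D + P, and the sum closes: P/(P + D) = (cA/cB)·exp(−κDt), where cA and cB are the charges of substrate and partner and t is the time. That gives me 3.29%. Target over P reads 5.37% late in the ochre run, so my share at 3.0 h is 0.182%.

The forecast, noting that target over substrate “stays near 0.05 in ochre”, gives 85%, 18.5%, 0.35% and over-reaction product in the lead; its last share is higher than mine.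

The flask gives 87.9%, 17.5%, 0.171%, and over-reaction product leads with 96.0% against 0.165% of target.

    substrate → intermediate A (k = 0.0340 s⁻¹)
    coupling partner + intermediate A → target (k = 0.230 M⁻¹ s⁻¹)
    coupling partner + intermediate A ⇌ intermediate B (K = 58.0 M⁻¹, k = 7.70 M⁻¹ s⁻¹)
    coupling partner + intermediate B ⇌ intermediate C (K = 980 M⁻¹, k = 3.20 M⁻¹ s⁻¹)
    target → over-reaction product (k = 0.00690 s⁻¹)

At 3.0 h the flask holds P of 3.83% of the substrate charged against my 3.29%, with intermediate A at 3.10% of the substrate charged. Now carry κ to the neighbouring flask with 1.5 mM of coupling partner. There D is 0.500 mM, and the same sum gives P of 16.8%, so about 83.2% of target and product together. That neighbouring flask stands at 84.9% of over-reaction product at 3.0 h.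

Readings and results are simulated on assumed constants; the scatter is artificial.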